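The route rests on building the quinone ring last, by a [4+2] benzannulation that forms C6–C1 and C2=C3 in one operation (quinone locants: C1, C4 carbonyl carbons; C2, C3 methoxy carbons; C5 chromanyl carbon; C6 CH). An α'-lithiated enaminone carries C3(OMe)–C4(=O)–C5(chromanyl)=C6; nitroketene dimethyl acetal supplies C2 with its methoxy group and C1 as a nitro-bearing carbon. Vinylic substitution, nitronate addition–elimination and aromatization should give a 4-nitrophenol, whose reduction and oxidative hydrolysis unmask the quinone. The step exploits the vicinal C2/C3 dimethoxy unit flanked by the para carbonyls. The chroman C3 stereocenter comes from an asymmetric hydrogenation.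

Key step: step 11

Assumption: dimethyl 2-(triphenylphosphoranylidene)butanedioate and 1,1-bis(methylsulfanyl)-2-nitroethene are taken as catalogue compounds, and the (R,R) ligand antipode in the hydrogenation is assigned by analogy with dehydroamino acid substrates, to be confirmed by correlation on the first run.

Step 1
Reactants: 1 2-hydroxy-3,4-dimethoxybenzaldehyde
Product: 2 2-(benzyloxy)-3,4-dimethoxybenzaldehyde
Conditions: BnBr, K2CO3, DMF, 60 °C
Reagents that add atoms: benzyl bromide, BrCc1ccccc1
Why: Williamson etherification of the phenoxide with a benzylic bromide masks the future 8-OH of ring A with a group that the last step removes under hydrogen.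

Step 2
Reactants: 2 2-(benzyloxy)-3,4-dimethoxybenzaldehyde
Product: 4 2-(benzyloxy)-3,4-dimethoxyphenol, via aryl formate 3 (not isolated)
Conditions: mCPBA, CH2Cl2, 0 to 25 °C; then K2CO3 (cat.), MeOH, 25 °C
Reagents that add atoms: mCPBA, OOC(=O)c1cccc(Cl)c1
Why: Dakin-type Baeyer–Villiger oxidation, in which the electron-rich aryl group migrates, followed by methanolysis of the formate, replaces the formyl group by the phenol oxygen that becomes O1 of the chroman.

Step 3
Reactants: 4 2-(benzyloxy)-3,4-dimethoxyphenol
Product: 5 3-(benzyloxy)-2-hydroxy-4,5-dimethoxybenzaldehyde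
Conditions: MgCl2, Et3N, (CH2O)n, MeCN, 80 °C; aq. HCl work-up
Reagents that add atoms: paraformaldehyde, C=O
Why: Casnati–Skattebøl ortho-formylation: the magnesium phenoxide directs formaldehyde to the only free ortho position, and a second formaldehyde takes up hydride from the benzylic alkoxide.

Step 4
Reactants: 5 3-(benzyloxy)-2-hydroxy-4,5-dimethoxybenzaldehyde; 6 dimethyl 2-(triphenylphosphoranylidene)butanedioate
Product: 7 dimethyl (2E)-2-{[3-(benzyloxy)-2-hydroxy-4,5-dimethoxyphenyl]methylidene}butanedioate
Conditions: PhMe, 90 °C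
Reagents that add atoms: none
Why: Wittig olefination with an ester-stabilized ylide should give the (E)-alkylidene succinate, in which the aryl group is trans to the conjugated ester, so the free phenol cannot close a coumarin.

Step 5
Reactants: 7 dimethyl (2E)-2-{[3-(benzyloxy)-2-hydroxy-4,5-dimethoxyphenyl]methylidene}butanedioate
Product: 8 dimethyl (2S)-2-{[3-(benzyloxy)-2-hydroxy-4,5-dimethoxyphenyl]methyl}butanedioate
Conditions: [Rh(cod)((R,R)-Et-DuPHOS)]BF4 (1 mol %), H2 (5 bar), MeOH, 25 °C
Reagents that add atoms: none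
Why: Asymmetric hydrogenation of a β-aryl itaconate: the alkene and the carbonyl of the CH2CO2Me arm chelate rhodium as an enamide does, so the bisphospholane should deliver hydrogen to one enantioface and set the (S)-center that becomes C3 of the chroman, while the benzyl ether is inert to a homogeneous rhodium catalyst.

Step 6
Reactants: 8 dimethyl (2S)-2-{[3-(benzyloxy)-2-hydroxy-4,5-dimethoxyphenyl]methyl}butanedioate
Product: 9 (2S)-2-{[3-(benzyloxy)-2-hydroxy-4,5-dimethoxyphenyl]methyl}butane-1,4-diol
Conditions: LiAlH4, THF, 0 to 25 °C; then H2O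
Reagents that add atoms: none
Why: Exhaustive hydride reduction of both esters (and of any dihydrocoumarin formed from 8 on standing) gives the triol without touching the stereocenter.

Step 7
Reactants: 9 (2S)-2-{[3-(benzyloxy)-2-hydroxy-4,5-dimethoxyphenyl]methyl}butane-1,4-diol
Product: 10 2-[(3S)-8-(benzyloxy)-6,7-dimethoxy-3,4-dihydro-2H-chromen-3-yl]ethan-1-ol
Conditions: PPh3, DIAD, THF, 0 to 25 °C
Reagents that add atoms: none
Why: Mitsunobu etherification in which the phenol is the only acidic pronucleophile and 6-exo-tet closure onto the CH2OH next to the stereocenter should outrun the seven-membered alternative, the stereocenter itself not being a reacting atom.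

Step 8
Reactants: 10 2-[(3S)-8-(benzyloxy)-6,7-dimethoxy-3,4-dihydro-2H-chromen-3-yl]ethan-1-ol
Product: 11 2-[(3S)-8-(benzyloxy)-6,7-dimethoxy-3,4-dihydro-2H-chromen-3-yl]acetaldehyde
Conditions: Dess–Martin periodinane, CH2Cl2, 0 to 25 °C
Reagents that add atoms: none
Why: Dess–Martin oxidation of the primary alcohol stops at the aldehyde under non-basic conditions, and the stereocenter is β to the carbonyl and cannot epimerize by enolization.

Step 9
Reactants: 11 2-[(3S)-8-(benzyloxy)-6,7-dimethoxy-3,4-dihydro-2H-chromen-3-yl]acetaldehyde; 12 methoxyacetyl chloride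
Product: 14 (3E)-3-[(3S)-8-(benzyloxy)-6,7-dimethoxy-3,4-dihydro-2H-chromen-3-yl]-1-methoxy-4-(morpholin-4-yl)but-3-en-2-one, via enamine 13 (not isolated)
Conditions: morpholine, 4 Å molecular sieves, PhMe, 25 °C; filter, concentrate; then 12, Et3N, CH2Cl2, 0 to 25 °C
Reagents that add atoms: morpholine, C1COCCN1
Why: Stork enamine acylation: the β-carbon of the aldehyde enamine is acylated (directly or through the aminocyclobutanone of methoxyketene, which opens to the same vinylogous amide), so the formyl carbon becomes C6 and the methoxyacetyl group supplies C4 and C3 without a regiochemical choice; the alkene geometry is of no consequence.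

Step 10
Reactants: 15 1,1-bis(methylsulfanyl)-2-nitroethene
Product: 16 1,1-dimethoxy-2-nitroethene
Conditions: NaOMe (2.2 equiv), MeOH, 0 to 25 °C; then AcOH; handled dry
Reagents that add atoms: sodium methoxide, C[O-].[Na+]
Why: Twofold vinylic substitution (addition–elimination) at the push–pull carbon of the nitroalkene should exchange both methylsulfanyl groups for methoxy groups, driven by excess methoxide and loss of volatile methanethiol.

Step 11
Reactants: 14 (3E)-3-[(3S)-8-(benzyloxy)-6,7-dimethoxy-3,4-dihydro-2H-chromen-3-yl]-1-methoxy-4-(morpholin-4-yl)but-3-en-2-one; 16 1,1-dimethoxy-2-nitroethene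
Product: 18 6-[(3S)-8-(benzyloxy)-6,7-dimethoxy-3,4-dihydro-2H-chromen-3-yl]-2,3-dimethoxy-4-nitrophenol, via open-chain nitrodienone 17 (not isolated)
Conditions: LiN(iPr)2 (1.15 equiv), THF, −78 °C; 16, −78 to 0 °C; then AcOH (5 equiv), 50 °C
Reagents that add atoms: none
Why: Proposed new method: LiN(iPr)2 should remove a proton from the C3 methylene of 14 (kinetic α'-deprotonation of a vinylogous amide), and this enolate should add to the acetal carbon of 16 and expel methoxide (vinylic substitution), which makes the C2–C3 bond with both methoxy groups in place and gives 17; in the acetic acid buffer the nitro-bearing carbon C1 of 17, as its nitronate, then adds to C6 of the protonated vinylogous amide, morpholine leaves, and tautomerization delivers the aromatic 4-nitrophenol 18, in which C2=C3 is a ring double bond. The closest known reaction types are the substitution of nitroketene acetals by carbanions, the condensation of enaminones with nitromethyl compounds and the annulation of nitromalonaldehyde with ketones to 4-nitrophenols; their merger into a [4+2] ring synthesis is what is new. The ring closes in the 6-endo-trig mode, and no stereocenter is created, the transient one at C3 of 17 being erased on aromatization. The step needs deprotonation at C3 and not at the γ-position (the chroman C3–H), which the hindered amide base at −78 °C and the acidifying methoxy group should secure and which also protects the existing stereocenter. Regiochemistry is fixed because each partner has one donor and one acceptor terminus (C3 donor and C6 acceptor in 14, C2 acceptor and C1 donor in 16), and irreversible aromatization pulls the reversible additions forward.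

Step 12
Reactants: 18 6-[(3S)-8-(benzyloxy)-6,7-dimethoxy-3,4-dihydro-2H-chromen-3-yl]-2,3-dimethoxy-4-nitrophenol
Product: 20 2,3-dimethoxy-5-[(3S)-8-hydroxy-6,7-dimethoxy-3,4-dihydro-2H-chromen-3-yl]cyclohexa-2,5-diene-1,4-dione, via aminophenol 19 (not isolated)
Conditions: H2 (1 bar), palladium on carbon (Pd/C), EtOAc–MeOH, 25 °C; filter under argon; then aq. FeCl3, EtOAc, 0 °C
Reagents that add atoms: water, O
Why: Hydrogenation over palladium reduces the nitro group and cleaves the benzyl ether, and FeCl3 then oxidizes the 4-aminophenol to the quinone monoimine, which water hydrolyses to the para-quinone under acidic, non-epimerizing conditions that should leave the much less oxidizable ring A phenol alone.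

Compound list
1 | 2-hydroxy-3,4-dimethoxybenzaldehyde | COc1ccc(C=O)c(O)c1OC | starting material
2 | 2-(benzyloxy)-3,4-dimethoxybenzaldehyde | COc1ccc(C=O)c(OCc2ccccc2)c1OC | intermediate
3 | 2-(benzyloxy)-3,4-dimethoxyphenyl formate | COc1ccc(OC=O)c(OCc2ccccc2)c1OC | intermediate (not isolated)
4 | 2-(benzyloxy)-3,4-dimethoxyphenol | COc1ccc(O)c(OCc2ccccc2)c1OC | intermediate
5 | 3-(benzyloxy)-2-hydroxy-4,5-dimethoxybenzaldehyde | COc1cc(C=O)c(O)c(OCc2ccccc2)c1OC | intermediate
6 | dimethyl 2-(triphenylphosphoranylidene)butanedioate | COC(=O)CC(C(=O)OC)=P(c1ccccc1)(c1ccccc1)c1ccccc1 | starting material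
7 | dimethyl (2E)-2-{[3-(benzyloxy)-2-hydroxy-4,5-dimethoxyphenyl]methylidene}butanedioate | COC(=O)C/C(C(=O)OC)=C\c1cc(OC)c(OC)c(OCc2ccccc2)c1O | intermediate
8 | dimethyl (2S)-2-{[3-(benzyloxy)-2-hydroxy-4,5-dimethoxyphenyl]methyl}butanedioate | COC(=O)C[C@H](Cc1cc(OC)c(OC)c(OCc2ccccc2)c1O)C(=O)OC | intermediate
9 | (2S)-2-{[3-(benzyloxy)-2-hydroxy-4,5-dimethoxyphenyl]methyl}butane-1,4-diol | OCC[C@H](Cc1cc(OC)c(OC)c(OCc2ccccc2)c1O)CO | intermediate
10 | 2-[(3S)-8-(benzyloxy)-6,7-dimethoxy-3,4-dihydro-2H-chromen-3-yl]ethan-1-ol | OCC[C@H]1COc2c(cc(OC)c(OC)c2OCc3ccccc3)C1 | intermediate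
11 | 2-[(3S)-8-(benzyloxy)-6,7-dimethoxy-3,4-dihydro-2H-chromen-3-yl]acetaldehyde | O=CC[C@H]1COc2c(cc(OC)c(OC)c2OCc3ccccc3)C1 | intermediate
12 | methoxyacetyl chloride | COCC(Cl)=O | starting material
13 | 4-{(E)-2-[(3S)-8-(benzyloxy)-6,7-dimethoxy-3,4-dihydro-2H-chromen-3-yl]ethenyl}morpholine | O1CCN(CC1)/C=C/[C@H]2COc3c(cc(OC)c(OC)c3OCc4ccccc4)C2 | intermediate (not isolated)
14 | (3E)-3-[(3S)-8-(benzyloxy)-6,7-dimethoxy-3,4-dihydro-2H-chromen-3-yl]-1-methoxy-4-(morpholin-4-yl)but-3-en-2-one | COCC(=O)/C(=C/N1CCOCC1)[C@H]2COc3c(cc(OC)c(OC)c3OCc4ccccc4)C2 | intermediate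
15 | 1,1-bis(methylsulfanyl)-2-nitroethene | CSC(SC)=C[N+](=O)[O-] | starting material
16 | 1,1-dimethoxy-2-nitroethene | COC(OC)=C[N+](=O)[O-] | intermediate
17 | (1E)-2-[(3S)-8-(benzyloxy)-6,7-dimethoxy-3,4-dihydro-2H-chromen-3-yl]-4,5-dimethoxy-1-(morpholin-4-yl)-6-nitrohexa-1,5-dien-3-one (both C4 epimers, C5=C6 geometry not fixed) | COC(C(=O)/C(=C/N1CCOCC1)[C@H]2COc3c(cc(OC)c(OC)c3OCc4ccccc4)C2)C(OC)=C[N+](=O)[O-] | intermediate (not isolated)
18 | 6-[(3S)-8-(benzyloxy)-6,7-dimethoxy-3,4-dihydro-2H-chromen-3-yl]-2,3-dimethoxy-4-nitrophenol | COc1c(OC)c([N+](=O)[O-])cc([C@H]2COc3c(cc(OC)c(OC)c3OCc4ccccc4)C2)c1O | intermediate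
19 | 4-amino-6-[(3S)-8-hydroxy-6,7-dimethoxy-3,4-dihydro-2H-chromen-3-yl]-2,3-dimethoxyphenol | COc1c(OC)c(N)cc([C@H]2COc3c(cc(OC)c(OC)c3O)C2)c1O | intermediate (not isolated)
20 | 2,3-dimethoxy-5-[(3S)-8-hydroxy-6,7-dimethoxy-3,4-dihydro-2H-chromen-3-yl]cyclohexa-2,5-diene-1,4-dione | COC1=C(OC)C(=O)C([C@H]2COc3c(cc(OC)c(OC)c3O)C2)=CC1=O | target

Total step count: 12. Longest linear sequence: 11 steps (steps 1 to 9, 11 and 12); step 10 is a one-step side branch.

Steps most likely to fail

1. Step 11 (new method). The lithiated enaminone may condense with itself, or the nitroketene acetal may be degraded by the methoxide that is released, before the first bond forms. The ring closure of 17 may also stall, because the vinylogous amide is a weak acceptor. The fallback uses known chemistry and gives up the one-operation ring construction. It sets out from aldehyde 11, which nonafluorobutanesulfonyl fluoride and the phosphazene base P2-Et in DMF should convert into the enol nonaflate F1 and, by elimination in the same flask, into the terminal alkyne F2. Lithiation with n-BuLi (THF, −78 °C) and addition to dimethyl squarate gives the 4-alkynyl-4-hydroxycyclobutenone F3. Moore cyclization in toluene at 110 °C gives the benzyl-protected quinone F4. Hydrogenolysis over Pd/C gives the hydroquinone F5, which Ag2O oxidizes to 20, where the fallback rejoins the route.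

2. Step 9. Dehydrochlorination of 12 to methoxyketene and its oligomerization, or acylation at nitrogen followed by loss of the enamine, may divert the C-acylation. The fallback sets out from 11 and replaces the neutral enamine by an aza-enolate. Condensation with tert-butylamine gives the imine F6. Deprotonation with LiN(iPr)2 (THF, −78 °C) and acylation with N-methoxy-N-methyl-2-methoxyacetamide gives the secondary enaminone F7. Amine exchange with morpholine (AcOH cat., toluene, 80 °C) returns to 14.

3. Step 5. Enantioface discrimination may be eroded and the catalyst slowed, because the substrate is a diester with a free ortho-phenol that can compete for rhodium. The fallback sets out from 7 and switches to carboxylate-directed hydrogenation. Regioselective saponification of the non-conjugated ester (LiOH, 2 equiv, THF–water, 0 °C) gives the half-acid F8. Hydrogenation with the same rhodium bisphospholane catalyst in MeOH containing NaOMe, the well-established regime for alkylidene succinate half-esters, gives the (S)-half-acid F9. LiAlH4 reduces acid and ester alike and returns to triol 9.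

Further compounds
F1 | step 11 | 2-[(3S)-8-(benzyloxy)-6,7-dimethoxy-3,4-dihydro-2H-chromen-3-yl]ethenyl nonafluorobutane-1-sulfonate (E/Z mixture) | FC(F)(F)C(F)(F)C(F)(F)C(F)(F)S(=O)(=O)OC=C[C@H]1COc2c(cc(OC)c(OC)c2OCc3ccccc3)C1
F2 | step 11 | (3S)-8-(benzyloxy)-3-ethynyl-6,7-dimethoxy-3,4-dihydro-2H-chromene | C#C[C@H]1COc2c(cc(OC)c(OC)c2OCc3ccccc3)C1
F3 | step 11 | 4-{[(3S)-8-(benzyloxy)-6,7-dimethoxy-3,4-dihydro-2H-chromen-3-yl]ethynyl}-4-hydroxy-2,3-dimethoxycyclobut-2-en-1-one (carbinol center not controlled) | COC1=C(OC)C(O)(C#C[C@H]2COc3c(cc(OC)c(OC)c3OCc4ccccc4)C2)C1=O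
F4 | step 11 | 5-[(3S)-8-(benzyloxy)-6,7-dimethoxy-3,4-dihydro-2H-chromen-3-yl]-2,3-dimethoxycyclohexa-2,5-diene-1,4-dione | COC1=C(OC)C(=O)C([C@H]2COc3c(cc(OC)c(OC)c3OCc4ccccc4)C2)=CC1=O
F5 | step 11 | 5-[(3S)-8-hydroxy-6,7-dimethoxy-3,4-dihydro-2H-chromen-3-yl]-2,3-dimethoxybenzene-1,4-diol | COc1c(OC)c(O)cc([C@H]2COc3c(cc(OC)c(OC)c3O)C2)c1O
F6 | step 9 | (E)-N-tert-butyl-2-[(3S)-8-(benzyloxy)-6,7-dimethoxy-3,4-dihydro-2H-chromen-3-yl]ethan-1-imine | CC(C)(C)/N=C/C[C@H]1COc2c(cc(OC)c(OC)c2OCc3ccccc3)C1
F7 | step 9 | (3Z)-4-(tert-butylamino)-3-[(3S)-8-(benzyloxy)-6,7-dimethoxy-3,4-dihydro-2H-chromen-3-yl]-1-methoxybut-3-en-2-one | COCC(=O)/C(=C\NC(C)(C)C)[C@H]1COc2c(cc(OC)c(OC)c2OCc3ccccc3)C1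
F8 | step 5 | (3E)-4-[3-(benzyloxy)-2-hydroxy-4,5-dimethoxyphenyl]-3-(methoxycarbonyl)but-3-enoic acid | OC(=O)C/C(C(=O)OC)=C\c1cc(OC)c(OC)c(OCc2ccccc2)c1O
F9 | step 5 | (3S)-4-[3-(benzyloxy)-2-hydroxy-4,5-dimethoxyphenyl]-3-(methoxycarbonyl)butanoic acid | OC(=O)C[C@H](Cc1cc(OC)c(OC)c(OCc2ccccc2)c1O)C(=O)OC
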